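**Target first.** The target in cedar reads 12% at 20.0 min and 3% at 60.0 min, so it is a passing stage, and the share you are asked for depends on how far a flask has got.

| flask | starting material | reagent | second substrate | remark | time |
|---|---|---|---|---|---|
| cedar | 0.20 M | 0.24 M | 0.20 M | run made earlier |  |
| alder | 0.28 M | 0.24 M | 0.20 M | run made earlier |  |
| birch | 0.44 M | 0.24 M | 0.20 M | run made earlier |  |
| maple | 0.20 M | 0.24 M | 0.30 M | run made earlier |  |
| winter | 0.20 M | 0.240 M (in portions, 2, over 80 min) | 0.200 M | first portion at the start, last at 80 min | 2.0 h |
| autumn | 0.20 M | 0.240 M (fed, over 80 min) | 0.200 M | all else is in the flask from the start; the feed brings no volume worth counting | 2.0 h |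
| dawn | 0.20 M | 0.240 M | 0.200 M | everything together at the start | 2.0 h |
| midnight | 0.20 M | 0.240 M | 0.200 M (fed, over 80 min) | all else is in the flask from the start; the feed brings no volume worth counting | 2.0 h |

- cedar (time / min: target / %, over-reaction product / %): 10.0: 10, 2; 20.0: 12, 9; 30.0: 10, 13; 60.0: 3, 24; 120: 6, 37
- alder (time / min: target / %, over-reaction product / %): 20.0: 9, 8; 40.0: 9, 14; 60.0: 6, 22; 80.0: 4, 24; 90.0: 1, 24
- birch (time / min: target / %, over-reaction product / %): 20.0: 7, 6; 40.0: 4, 10; 60.0: 3, 17; 80.0: 3, 15; 90.0: 2, 16
- maple (time / min: target / %, over-reaction product / %): 8.00: 9, 2; 15.0: 10, 6; 25.0: 9, 12; 50.0: 9, 21; 90.0: 7, 33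

(scatter of a reading: 1.5 percentage points)



1. the flask that comes out highest in share of target in target plus over-reaction product, or "all alike" when all lie within 1.5 percentage points (winter / autumn / dawn / midnight / all alike)
2. share of target in target plus over-reaction product at the end, winter
3. share of target in target plus over-reaction product at the end, autumn
4. share of target in target plus over-reaction product at the end, dawn
5. share of target in target plus over-reaction product at the end, midnight

**The clock.** Maple lifts second substrate by a factor of 1.50 over cedar, yet its over-reaction product reads 21% at 50.0 min against cedar's 24% at 60.0 min. Cedar, alder, birch and maple share one reagent charge, so first order in reagent is my assumption, a pseudo-first-order clock, and not a reading. Winter and autumn have been given on average half their reagent charge during the addition, so they collect 80.0 min, against 120 min for dawn and midnight. That is reagent time, the time integral of reagent delivered as a fraction of its charge, with spending not counted.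

**Turned round.** On this clock, for "all alike", cedar's share at 80.0 min would have to lie within 1.5 percentage points of its share at 120 min. Hold target at the mean of cedar's last two readings, 4.50%, and draw a line between its last two over-reaction readings, which gives 28.3% at 80.0 min. My shares are then 13.7% and 10.8%, a gap of 2.9 points, wider than the margin, though a rough one, with readings good to 1.5 points.

**The forecast.** It names winter, with 17% for winter, 16% for autumn, 11% for dawn and 11% for midnight: “Both steps seem to follow reagent, so dosing mainly slows progress rather than changing the path.” My dosed share of 13.7% lies lower than its autumn figure. Like the forecast, I put the dosed flasks above dawn and midnight, but my clock gives winter and autumn the same reagent time, so it does not part them.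

**The flask.** The result is winter, with winter 17.0%, autumn 15.1%, dawn 7.43% and midnight 6.95%.

    target → over-reaction product (k = 7.60 × 10⁻⁴ s⁻¹)
    second substrate ⇌ dormant form (K = 1.60, k = 4.10 × 10⁻⁴ s⁻¹)
    starting material + target → side product (k = 0.00430 L mol⁻¹ s⁻¹)
    second substrate + reagent ⇌ second product (K = 3.20 L mol⁻¹, k = 5.30 × 10⁻⁴ L mol⁻¹ s⁻¹)
    starting material + reagent ⇌ target (K = 13.0 L mol⁻¹, k = 0.00150 L mol⁻¹ s⁻¹)

**Same clock.** In midnight at 2.00 h, target is used 5.2 times faster by turning into over-reaction product than by the side-product step. Over-reaction product stands there at 39.2%, target at 2.93%. Read the midnight flask at 80 min instead: its reagent time is 80.0 min, so the clock gives my 13.7%. The computed share there is 13.6%.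

(The readings were computed on assumed constants.)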